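**Retrosynthetic overview**

- Eudesmane numbering is used for every compound (ring A = C1–C5 and C10, ring B = C5–C10). The O6 ester is cut to diol 18 and silyl-protected 3-hydroxycinnamic acid 21. The 6β-OH and H-7α are traced back to the C6=C7 alkene of 16 (β-epoxidation steered by O4, then opening by trivalent titanium), and CH3-14 to an angular formyl group.
- Rings A and B are closed together in one intramolecular Diels–Alder reaction of the acyclic trienal 13: diene C5=C6–C7=C8 and dienophile C9=C10 (formyl carbon C14) form C5–C10 and C8–C9.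
- Feature on which this rests: C4 carries CH3-15, OH, a saturated arm (C3) and an unsaturated arm (C5), which is the substitution of the carbinol carbon of (S)-linalool. Its 4β-hydroxyl is axial on ring A and 1,3-diaxial to C14 on C10, so this one bought stereocentre can set C5 and C10 while ring A forms as a chair.
- Trienal 13 is assembled from (S)-linalool 1: O-silylation, cleavage of the trisubstituted alkene to the C1 alcohol, Heck coupling of the vinyl group with alkenyl triflate 7 (C7, C8, isopropyl), alkylation of the C1 iodide with a metalated acetaldehyde imine (C10, C14), desilylation and α-methylenation (C9).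

Key step: step 9

Assumption: (S)-(+)-linalool 1 is used in high enantiomeric purity, because its carbinol carbon (C4) is the only source of absolute configuration in the route.

**Route**

Step 1
Reactants: 1 (S)-(+)-linalool
Product: 2 (3S)-3,7-dimethyl-3-(triethylsilyloxy)octa-1,6-diene
Conditions: Et3SiOTf, 2,6-lutidine, CH2Cl2, −78 to 0 °C
Reagents that add atoms: triethylsilyl trifluoromethanesulfonate, CC[Si](CC)(CC)OS(=O)(=O)C(F)(F)F
Why: Silylation of a tertiary alcohol by a silyl triflate with a hindered pyridine base is routine and leaves the stereocentre untouched, and the ether is needed so that O4 cannot close a tetrahydrofuran onto C1 once C1 carries iodide.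

Step 2
Reactants: 2 (3S)-3,7-dimethyl-3-(triethylsilyloxy)octa-1,6-diene
Product: 4 (4S)-4-methyl-4-(triethylsilyloxy)hex-5-en-1-ol, via ozonide 3 (not isolated)
Conditions: O3 (1 equiv), CH2Cl2, Sudan Red 7B as end-point indicator, −78 °C; then NaBH4, MeOH, −78 °C to rt
Reagents that add atoms: ozone, [O-][O+]=O
Why: Ozonolysis with reductive work-up: ozone consumes the electron-rich trisubstituted alkene far faster than the vinyl group, which is monosubstituted and sits next to the silyloxy-bearing quaternary carbon, the dye marks the end point, and NaBH4 reduces the ozonide to the primary C1 alcohol.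

Step 3
Reactants: 5 3-methylbutan-2-one
Product: 7 3-methylbut-1-en-2-yl trifluoromethanesulfonate, via lithium enolate 6 (not isolated)
Conditions: LiN(iPr)2, THF, −78 °C; then PhNTf2, −78 to 0 °C
Reagents that add atoms: N-phenylbis(trifluoromethanesulfonimide), O=S(=O)(N(c1ccccc1)S(=O)(=O)C(F)(F)F)C(F)(F)F
Why: Kinetic deprotonation of the methyl ketone on its methyl side at −78 °C followed by O-sulfonylation of the enolate with PhNTf2 is the standard enol triflate synthesis and gives the 1,1-disubstituted alkenyl triflate.

Step 4
Reactants: 4 (4S)-4-methyl-4-(triethylsilyloxy)hex-5-en-1-ol; 7 3-methylbut-1-en-2-yl trifluoromethanesulfonate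
Product: 8 (4S,5E)-4,8-dimethyl-7-methylidene-4-(triethylsilyloxy)non-5-en-1-ol
Conditions: Pd(OAc)2 (5 mol%), PPh3 (10 mol%), Et3N, LiCl, DMF, 70 °C
Reagents that add atoms: none
Why: Heck reaction: the alkenylpalladium species formed by oxidative addition of 7 to zerovalent palladium adds to the terminal carbon of the vinyl group (the inner carbon is shielded by the quaternary C4), and syn β-hydride elimination, possible only from C6, gives the E-configured C5=C6 bond of the 2-isopropyl-1,3-diene.

Step 5
Reactants: 8 (4S,5E)-4,8-dimethyl-7-methylidene-4-(triethylsilyloxy)non-5-en-1-ol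
Product: 9 (4S,5E)-1-iodo-4,8-dimethyl-7-methylidene-4-(triethylsilyloxy)non-5-ene
Conditions: PPh3, I2, imidazole, CH2Cl2, 0 °C
Reagents that add atoms: iodine, II
Why: Appel-type iodination: SN2 displacement of the primary alkoxyphosphonium ion by iodide under imidazole buffering leaves the tertiary silyl ether and the diene untouched.

Step 6
Reactants: 9 (4S,5E)-1-iodo-4,8-dimethyl-7-methylidene-4-(triethylsilyloxy)non-5-ene
Product: 11 (6S,7E)-6,10-dimethyl-9-methylidene-6-(triethylsilyloxy)undec-7-enal, via N-tert-butyl imine 10 (not isolated)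
Conditions: N-tert-butylethanimine, LiN(iPr)2, THF, −78 to 0 °C; then 9, −78 °C to rt; then aq. AcOH/NaOAc (pH 4.5), rt
Reagents that add atoms: N-tert-butylethanimine, CC=NC(C)(C)C; water, O
Why: Metalloenamine (aza-enolate) alkylation: the lithiated acetaldehyde imine displaces the unhindered primary iodide by SN2 and so brings in C10 and C14, and buffered hydrolysis of the imine frees the aldehyde without ionising the dienylic silyl ether.

Step 7
Reactants: 11 (6S,7E)-6,10-dimethyl-9-methylidene-6-(triethylsilyloxy)undec-7-enal
Product: 12 (6S,7E)-6-hydroxy-6,10-dimethyl-9-methylideneundec-7-enal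
Conditions: Bu4NF, AcOH, THF, rt
Reagents that add atoms: none
Why: Fluoride-induced cleavage of the silyl ether, buffered with acetic acid so that the enolisable aldehyde does not undergo aldol reactions, frees the tertiary hydroxyl that the cycloaddition needs.

Step 8
Reactants: 12 (6S,7E)-6-hydroxy-6,10-dimethyl-9-methylideneundec-7-enal
Product: 13 (6S,7E)-6-hydroxy-6,10-dimethyl-2,9-dimethylideneundec-7-enal
Conditions: 37% aq. CH2O, pyrrolidine (10 mol%), propionic acid (10 mol%), i-PrOH, 45 °C
Reagents that add atoms: formaldehyde, C=O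
Why: α-Methylenation of an aldehyde by amine-catalysed Mannich condensation with formaldehyde and elimination of the amine gives the 2-alkylacrolein (C9), under weakly buffered conditions that leave the tertiary dienylic alcohol alone.

Step 9
Reactants: 13 (6S,7E)-6-hydroxy-6,10-dimethyl-2,9-dimethylideneundec-7-enal
Product: 14 4β-hydroxy-5α-eudesm-6-en-14-al (trans-fused, formyl group β on C10; may rest as its 4,14-lactol)
Conditions: toluene (0.01 M), BHT, base-washed sealed tube, 130 °C
Reagents that add atoms: none
Why: Thermal, concerted but asynchronous [4+2] cycloaddition of normal electron demand, a type 1 intramolecular Diels–Alder reaction of a 1,7,9-decatriene with a 2-alkylacrolein dienophile, which is a known reaction class: the nucleophilic diene terminus C8 bonds to the acrolein β-carbon C9 and C5 bonds to C10. Ring B closes as the cyclohexene of the cycloaddition (C5–C10 and C8–C9 formed, C6=C7 left behind), and ring A closes through the same C5–C10 bond across the four-carbon tether C1–C4, which folds as a chair. C10 relative to C5 is set by the endo position of the formyl group (tether exo) together with the E geometry of C5=C6, which places H-5 and the formyl group anti and gives the trans ring fusion. C5 and C10 relative to C4 are set by the chair tether: the chair with CH3-15 equatorial and the hydroxyl axial is preferred, because an axial methyl group would clash 1,3-diaxially with the formyl group, whereas the axial hydroxyl can hydrogen-bond to the formyl oxygen, which also lowers the LUMO of the dienophile. The step therefore needs endo selectivity and diastereofacial selectivity, and both are read from the two substituents on C4, while the isopropyl group on C7 raises the s-cis population of the diene. No Lewis acid is used because the tertiary dienylic alcohol would ionise, and high dilution with a radical inhibitor in base-washed glass holds back dimerisation of the acrolein.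

Step 10
Reactants: 14 4β-hydroxy-5α-eudesm-6-en-14-al
Product: 16 5α-eudesm-6-en-4β-ol, via hydrazone 15 (not isolated)
Conditions: N2H4·H2O, diethylene glycol, 130 °C; then KOH, 200 °C
Reagents that add atoms: none
Why: Wolff–Kishner reduction in the Huang-Minlon form: hydrazine traps the open form of the lactol as the hydrazone, and base-induced loss of N2 at 200 °C turns the angular formyl group into CH3-14, while the tertiary alkoxide and the isolated C6=C7 alkene are inert to hot KOH.

Step 11
Reactants: 16 5α-eudesm-6-en-4β-ol
Product: 17 6β,7β-epoxy-5α-eudesman-4β-ol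
Conditions: VO(acac)2 (5 mol%), t-BuOOH (decane), toluene, rt
Reagents that add atoms: tert-butyl hydroperoxide, CC(C)(C)OO
Why: Hydroxyl-directed epoxidation of a homoallylic alcohol: the vanadium alkoxide formed at the axial 4β-hydroxyl carries the bound tert-butyl peroxide to the β face of C6=C7 and so sets C6 and C7 as the 6β,7β-epoxide, which the cis hydroxyl cannot open from the rear.

Step 12
Reactants: 17 6β,7β-epoxy-5α-eudesman-4β-ol
Product: 18 5α,7αH-eudesmane-4β,6β-diol
Conditions: Cp2TiCl2, Zn dust, THF, rt (gives Cp2TiCl); then 17, 1,4-cyclohexadiene, rt; aq. NaH2PO4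
Reagents that add atoms: none
Why: Reductive epoxide opening by single-electron transfer from Cp2TiCl (trivalent titanium): the C7–O bond breaks to the tertiary C7 radical while the titanium alkoxide keeps the 6β C–O bond, and hydrogen-atom transfer from 1,4-cyclohexadiene along the axial α trajectory, opposite the bulky 6β-titanoxy group, sets H-7 α with the isopropyl group equatorial.

Step 13
Reactants: 19 (E)-3-hydroxycinnamic acid
Product: 21 (E)-3-[3-(tert-butyldimethylsilyloxy)phenyl]prop-2-enoic acid, via bis-silyl compound 20 (not isolated)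
Conditions: TBSCl, imidazole, DMF, rt; then AcOH/THF/H2O, rt
Reagents that add atoms: tert-butyldimethylsilyl chloride, CC(C)(C)[Si](C)(C)Cl
Why: Silylation of both hydroxyls followed by selective hydrolysis of the far more labile silyl ester leaves the phenol as its TBS ether and the acid free.

Step 14
Reactants: 18 5α,7αH-eudesmane-4β,6β-diol; 21 (E)-3-[3-(tert-butyldimethylsilyloxy)phenyl]prop-2-enoic acid
Product: 23 4β-hydroxy-5α,7αH-eudesman-6β-yl (E)-3-[3-(tert-butyldimethylsilyloxy)phenyl]prop-2-enoate, via mixed anhydride 22 (not isolated)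
Conditions: 21, 2,4,6-trichlorobenzoyl chloride, Et3N, THF, rt; then 18, DMAP, toluene, 60 °C
Reagents that add atoms: none
Why: Yamaguchi esterification: DMAP opens the mixed anhydride at the cinnamoyl carbonyl and the acylpyridinium ion acylates the secondary axial 6β-hydroxyl, while the tertiary 4β-hydroxyl is too hindered to react.

Step 15
Reactants: 23 4β-hydroxy-5α,7αH-eudesman-6β-yl (E)-3-[3-(tert-butyldimethylsilyloxy)phenyl]prop-2-enoate
Product: 24 4β-hydroxy-5α,7αH-eudesman-6β-yl (E)-3-(3-hydroxyphenyl)prop-2-enoate (CNP0283603.1)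
Conditions: Bu4NF, AcOH, THF, 0 °C
Reagents that add atoms: none
Why: Fluoride cleaves the aryl silyl ether easily because phenoxide leaves well from silicon, and acetic acid buffering keeps the cinnamate ester and its E alkene intact, so the target results.

**Compound list**

1 | (S)-(+)-linalool, (3S)-3,7-dimethylocta-1,6-dien-3-ol | C=C[C@@](C)(O)CCC=C(C)C | starting material
2 | (3S)-3,7-dimethyl-3-(triethylsilyloxy)octa-1,6-diene | C=C[C@@](C)(O[Si](CC)(CC)CC)CCC=C(C)C | intermediate
3 | 3,3-dimethyl-5-[(3S)-3-methyl-3-(triethylsilyloxy)pent-4-en-1-yl]-1,2,4-trioxolane (ozonide, both epimers at the ring carbon) | C=C[C@@](C)(O[Si](CC)(CC)CC)CCC1OOC(C)(C)O1 | intermediate (not isolated)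
4 | (4S)-4-methyl-4-(triethylsilyloxy)hex-5-en-1-ol | C=C[C@@](C)(O[Si](CC)(CC)CC)CCCO | intermediate
5 | 3-methylbutan-2-one | CC(=O)C(C)C | starting material
6 | lithium 3-methylbut-1-en-2-olate | [Li+].[O-]C(=C)C(C)C | intermediate (not isolated)
7 | 3-methylbut-1-en-2-yl trifluoromethanesulfonate | C=C(OS(=O)(=O)C(F)(F)F)C(C)C | intermediate
8 | (4S,5E)-4,8-dimethyl-7-methylidene-4-(triethylsilyloxy)non-5-en-1-ol | OCCC[C@](C)(O[Si](CC)(CC)CC)/C=C/C(=C)C(C)C | intermediate
9 | (4S,5E)-1-iodo-4,8-dimethyl-7-methylidene-4-(triethylsilyloxy)non-5-ene | ICCC[C@](C)(O[Si](CC)(CC)CC)/C=C/C(=C)C(C)C | intermediate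
10 | N-tert-butyl imine of 11, (6S,7E)-N-tert-butyl-6,10-dimethyl-9-methylidene-6-(triethylsilyloxy)undec-7-en-1-imine | CC(C)(C)N=CCCCC[C@](C)(O[Si](CC)(CC)CC)/C=C/C(=C)C(C)C | intermediate (not isolated)
11 | (6S,7E)-6,10-dimethyl-9-methylidene-6-(triethylsilyloxy)undec-7-enal | O=CCCCC[C@](C)(O[Si](CC)(CC)CC)/C=C/C(=C)C(C)C | intermediate
12 | (6S,7E)-6-hydroxy-6,10-dimethyl-9-methylideneundec-7-enal | O=CCCCC[C@](C)(O)/C=C/C(=C)C(C)C | intermediate
13 | (6S,7E)-6-hydroxy-6,10-dimethyl-2,9-dimethylideneundec-7-enal (key-step precursor) | C=C(C=O)CCC[C@](C)(O)/C=C/C(=C)C(C)C | intermediate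
14 | 4β-hydroxy-5α-eudesm-6-en-14-al, (4S,5R,10S), trans-fused, OH and CHO both β (key-step product; ring-chain tautomer: 4,14-lactol) | CC(C)C1=C[C@H]2[C@@](C)(O)CCC[C@]2(C=O)CC1 | intermediate
15 | hydrazone of 14 | CC(C)C1=C[C@H]2[C@@](C)(O)CCC[C@]2(C=NN)CC1 | intermediate (not isolated)
16 | 5α-eudesm-6-en-4β-ol (CH3-14 β, H-5 α, OH β) | CC(C)C1=C[C@H]2[C@@](C)(O)CCC[C@]2(C)CC1 | intermediate
17 | 6β,7β-epoxy-5α-eudesman-4β-ol | CC(C)[C@@]12CC[C@@]3(C)CCC[C@](C)(O)[C@@H]3[C@@H]1O2 | intermediate
18 | 5α,7αH-eudesmane-4β,6β-diol, (4S,5S,6R,7S,10R) | CC(C)[C@@H]1CC[C@@]2(C)CCC[C@](C)(O)[C@@H]2[C@@H]1O | intermediate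
19 | (E)-3-hydroxycinnamic acid | O=C(O)/C=C/c1cccc(O)c1 | starting material
20 | tert-butyldimethylsilyl (E)-3-[3-(tert-butyldimethylsilyloxy)phenyl]prop-2-enoate | CC(C)(C)[Si](C)(C)OC(=O)/C=C/c1cccc(O[Si](C)(C)C(C)(C)C)c1 | intermediate (not isolated)
21 | (E)-3-[3-(tert-butyldimethylsilyloxy)phenyl]prop-2-enoic acid | O=C(O)/C=C/c1cccc(O[Si](C)(C)C(C)(C)C)c1 | intermediate
22 | (E)-3-[3-(tert-butyldimethylsilyloxy)phenyl]prop-2-enoic 2,4,6-trichlorobenzoic anhydride | O=C(/C=C/c1cccc(O[Si](C)(C)C(C)(C)C)c1)OC(=O)c1c(Cl)cc(Cl)cc1Cl | intermediate (not isolated)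
23 | 4β-hydroxy-5α,7αH-eudesman-6β-yl (E)-3-[3-(tert-butyldimethylsilyloxy)phenyl]prop-2-enoate | CC(C)[C@@H]1CC[C@@]2(C)CCC[C@](C)(O)[C@@H]2[C@@H]1OC(=O)/C=C/c1cccc(O[Si](C)(C)C(C)(C)C)c1 | intermediate
24 | 4β-hydroxy-5α,7αH-eudesman-6β-yl (E)-3-(3-hydroxyphenyl)prop-2-enoate, (4S,5S,6R,7S,10R), CNP0283603.1 | CC(C)[C@@H]1CC[C@@]2(C)CCC[C@](C)(O)[C@@H]2[C@@H]1OC(=O)/C=C/c1cccc(O)c1 | target

**Step count and risks**

Total step count: 15. Longest linear sequence: 13 steps (1, 2, 4 to 12, 14, 15).

The three steps most likely to fail:

1. Step 9 (key cycloaddition). The free hydroxyl may steer the face too weakly, so that the chair with CH3-15 axial or the exo-formyl (cis-fused) mode competes. The thermal reaction may also be slow enough for the acrolein to dimerise. The fallback is a Lewis-acid-promoted cycloaddition on the silyl ether; it sets out from 11 and returns at 14. The α-methylenation of step 8 applied to 11 would give (6S,7E)-6,10-dimethyl-2,9-dimethylidene-6-(triethylsilyloxy)undec-7-enal F1. Me2AlCl in CH2Cl2 at −78 °C would bind the formyl oxygen and drive the same type 1 cycloaddition cold to 4β-(triethylsilyloxy)-5α-eudesm-6-en-14-al F2. The aluminium-bound formyl group is larger, which should raise both the endo preference and the penalty for an axial CH3-15, and the silyl ether is much less prone to ionise than the free alcohol. Bu4NF/AcOH would then free the hydroxyl and give 14.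

2. Step 12 (opening of the epoxide, with step 11 feeding it). The C7 radical may lose a β-hydrogen to give allylic alcohols instead of taking hydrogen, or may take hydrogen on the β face; the directed epoxidation before it may also be slow. The fallback avoids the epoxide; it sets out from 16 and returns at 18. Hydroboration (BH3·THF, then NaOH/H2O2) should add boron to C6 and hydrogen to C7 from the α face, away from CH3-14, to give 5α,7αH-eudesmane-4β,6α-diol F3. Oxidation of the secondary alcohol only (Dess–Martin periodinane, NaHCO3) would give 4β-hydroxy-5α,7αH-eudesman-6-one F4, which is kept neutral and cold because it is a β-hydroxy ketone. Its isopropyl group is equatorial, the stable arrangement at the enolisable C7. LiBH(s-Bu)3 at −78 °C should attack the ketone from the α face, since the β face is screened by CH3-14 and O4, and give the axial 6β-alcohol 18.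

3. Step 14 (acylation of O6). The axial 6β-hydroxyl, flanked by CH3-14, O4 and the isopropyl group, may react too slowly with the bulky conjugated acyl donor, so that the mixed anhydride decays first. The fallback builds the cinnamate on the alcohol; it sets out from 18 and returns at 23. The small acyl donor diethylphosphonoacetic acid (DCC, DMAP, CH2Cl2) would give 4β-hydroxy-5α,7αH-eudesman-6β-yl 2-(diethoxyphosphoryl)acetate F5. A Horner–Wadsworth–Emmons reaction (LiCl, DBU, MeCN) with 3-(tert-butyldimethylsilyloxy)benzaldehyde F6, made from 3-hydroxybenzaldehyde with TBSCl and imidazole, would then form the E alkene and give 23.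

Further compounds
F1 | step 9 | (6S,7E)-6,10-dimethyl-2,9-dimethylidene-6-(triethylsilyloxy)undec-7-enal | C=C(C=O)CCC[C@](C)(O[Si](CC)(CC)CC)/C=C/C(=C)C(C)C
F2 | step 9 | 4β-(triethylsilyloxy)-5α-eudesm-6-en-14-al | CC(C)C1=C[C@H]2[C@@](C)(O[Si](CC)(CC)CC)CCC[C@]2(C=O)CC1
F3 | step 12 | 5α,7αH-eudesmane-4β,6α-diol | CC(C)[C@@H]1CC[C@@]2(C)CCC[C@](C)(O)[C@@H]2[C@H]1O
F4 | step 12 | 4β-hydroxy-5α,7αH-eudesman-6-one | CC(C)[C@@H]1CC[C@@]2(C)CCC[C@](C)(O)[C@@H]2C1=O
F5 | step 14 | 4β-hydroxy-5α,7αH-eudesman-6β-yl 2-(diethoxyphosphoryl)acetate | CC(C)[C@@H]1CC[C@@]2(C)CCC[C@](C)(O)[C@@H]2[C@@H]1OC(=O)CP(=O)(OCC)OCC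
F6 | step 14 | 3-(tert-butyldimethylsilyloxy)benzaldehyde | O=Cc1cccc(O[Si](C)(C)C(C)(C)C)c1
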